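**Retrosynthetic overview**
1. Target 34 ← triacetylation of tetraol lactone 33 ← SmI2 ketyl coupling of Z-enal C7 onto the C8 ketone of a β-keto ester, which closes the ten-membered ring and the γ-lactone together (C7–C8).
2. C17–C19 by crossed Claisen condensation at the C8 ester; C4–C5 by B-alkyl Suzuki coupling with (Z)-3-iodobut-2-en-1-ol; C2 carbinol by 1,3-syn reduction directed by O14.
3. Key step: an O14-silicon-tethered α-silylvinyl radical closes onto the enone β-carbon to forge C1–C2 (quaternary C1); the radical-derived boron enolate is trapped by ethyl glyoxylate (C9–C10, C9 carbinol).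
4. Ring A and its first stereocentre (C14) come from o-cresol by oxidative dearomatisation, selective hydrogenation and CBS reduction.
5. Ring order: cyclohexene ring A first (steps 1–8), then the ten-membered ring and the lactone in one operation (step 17).

Assumption: atoms are labelled with briarane numbering (C1–C20); the target SMILES corresponds to (1S,2R,5Z,7S,8S,9R,10S,14S,17R).

**Route**

Step 1
Reactants: 1 2-methylphenol (o-cresol)
Product: 2 4,4-dimethoxy-2-methylcyclohexa-2,5-dien-1-one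
Conditions: PhI(OAc)2 (2.1 equiv), MeOH, 0 °C → rt
Reagents that add atoms: methanol (CO)
Why: Hypervalent-iodine oxidative dearomatisation of a para-unsubstituted phenol in methanol gives the p-quinone monoketal; no stereocentre is formed.

Step 2
Reactants: 2 4,4-dimethoxy-2-methylcyclohexa-2,5-dien-1-one
Product: 3 4,4-dimethoxy-2-methylcyclohex-2-en-1-one
Conditions: H2 (1 atm), RhCl(PPh3)3 (3 mol %), benzene, rt
Reagents that add atoms: none
Why: Homogeneous hydrogenation with Wilkinson's catalyst reduces the disubstituted enone C=C and spares the trisubstituted, methyl-bearing one.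

Step 3
Reactants: 3 4,4-dimethoxy-2-methylcyclohex-2-en-1-one
Product: 5 (S)-4-hydroxy-3-methylcyclohex-2-en-1-one, via ketal alcohol 4 (not isolated)
Conditions: (R)-2-methyl-CBS-oxazaborolidine (C18H20BNO, 10 mol %), BH3·SMe2, THF, −20 °C; then 1 M HCl, THF, rt
Reagents that add atoms: water (O)
Why: Corey–Bakshi–Shibata reduction with the alkenyl branch as the large group gives the S carbinol (future C14), and acid work-up hydrolyses the allylic ketal to the transposed enone without touching the stereocentre.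

Step 4
Reactants: 6 chloro(dimethyl)vinylsilane
Product: 8 (1-bromovinyl)chlorodimethylsilane, via dibromide 7 (not isolated)
Conditions: Br2, CH2Cl2, −78 °C; then quinoline, 120 °C, distil
Reagents that add atoms: bromine (BrBr)
Why: Bromine addition to the vinylsilane followed by amine-induced dehydrobromination (the α-silyl hydrogen is the acidic one) gives the α-bromovinylsilane.

Step 5
Reactants: 5 (S)-4-hydroxy-3-methylcyclohex-2-en-1-one; 8 (1-bromovinyl)chlorodimethylsilane
Product: 9 (S)-4-{[(1-bromovinyl)dimethylsilyl]oxy}-3-methylcyclohex-2-en-1-one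
Conditions: Et3N, 4-(dimethylamino)pyridine (cat.), CH2Cl2, 0 °C
Reagents that add atoms: none
Why: Standard O-silylation of a secondary alcohol installs the radical precursor on O14.

Step 6 (key step)
Reactants: 9 (S)-4-{[(1-bromovinyl)dimethylsilyl]oxy}-3-methylcyclohex-2-en-1-one; 10 ethyl glyoxylate
Product: 12 ethyl (2R)-2-hydroxy-2-[(3aR,4S,7aS)-2,2,3a-trimethyl-3-methylidene-5-oxooctahydro-1,2-benzoxasilol-4-yl]acetate, via boron enolate 11 (not isolated)
Conditions: Bu3SnH (1.3 equiv, syringe pump), Et3B (3 equiv), air (trace), toluene, 0 °C; then 10 (3 equiv), −78 °C; pH 7 buffer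
Reagents that add atoms: none
Why: Proposed new method: Bu3Sn• abstracts Br, the O14-tethered α-silylvinyl radical closes 5-exo onto the enone β-carbon C1 (the tether forces C2 cis to O14 and sets the quaternary centre), the C10 α-keto radical is captured by Et3B as boron enolate 11, and 11 adds to the glyoxylate through a Zimmerman–Traxler chair on the convex face (C9 chain trans to C2, anti aldol giving 9R); the closest known reaction types are the Tamao–Ito bromovinylsilyl ether radical cyclisation and the tin hydride/Et3B radical Reformatsky-type aldol.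

Step 7
Reactants: 12 siloxane aldol
Product: 13 C9 tert-butyldimethylsilyl ether of 12
Conditions: t-BuMe2SiOTf, 2,6-lutidine, CH2Cl2, −78 °C
Reagents that add atoms: tert-butyldimethylsilyl trifluoromethanesulfonate (CC(C)(C)[Si](C)(C)OS(=O)(=O)C(F)(F)F)
Why: Silylation of the β-hydroxy ketone blocks retro-aldol and supplies a non-chelating group at O9 for step 17.

Step 8
Reactants: 13 silyl ether ketone
Product: 15 C11-methyl cyclohexene (C11=C12), via enol triflate 14 (not isolated)
Conditions: KN(SiMe3)2, THF, −78 °C; PhNTf2; then MeZnCl (2 equiv), Pd(PPh3)4 (5 mol %), rt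
Reagents that add atoms: methylzinc chloride (C[Zn]Cl)
Why: Kinetic deprotonation at the unhindered C12 methylene gives the C11=C12 enol triflate regioselectively, and Negishi coupling replaces triflate by methyl.

Step 9
Reactants: 15 alkenylsiloxane
Product: 16 β-hydroxy methyl ketone (C14–OH, C2 acetyl)
Conditions: H2O2 (30 %), KF, KHCO3, THF/MeOH, rt
Reagents that add atoms: hydrogen peroxide (OO)
Why: Tamao oxidation converts the alkenyl C–Si bond into an enol (then the C2 ketone) and releases O14; no stereocentre is touched.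

Step 10
Reactants: 16 β-hydroxy methyl ketone
Product: 19 β-hydroxy vinyl ketone (C2 ketone, C3=C4), via Mannich base 17 (not isolated), via trimethylammonium iodide 18 (not isolated)
Conditions: LiN(SiMe3)2 (2.2 equiv), THF, −78 °C; Me2N=CH2+ I−; aqueous work-up; MeI, CH2Cl2, rt; then DBU, 0 °C
Reagents that add atoms: N,N-dimethylmethyleneiminium iodide (C=[N+](C)C.[I-])
Why: Mannich α-methylenation (Eschenmoser's salt, quaternisation, E1cB elimination) is regiospecific because C3 is the only enolisable position of the C2 ketone.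

Step 11
Reactants: 19 β-hydroxy vinyl ketone
Product: 20 syn-1,3-diol (C2 R, vinyl carbinol)
Conditions: Et2BOMe, THF/MeOH (4:1), −78 °C; NaBH4; MeOH azeotrope
Reagents that add atoms: none
Why: Narasaka–Prasad reduction: external hydride attacks the O14–B–O2 chelate on the face of the angular methyl, away from the C10 side chain, giving the 1,3-syn diol and thus 2R.

Step 12
Reactants: 20 syn-1,3-diol
Product: 21 C2,C14 acetonide
Conditions: Me2C(OMe)2, pyridinium p-toluenesulfonate (cat.), CH2Cl2, rt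
Reagents that add atoms: 2,2-dimethoxypropane (COC(C)(C)OC)
Why: Ketalisation of the syn-1,3-diol gives a chair dioxane and masks both hydroxyls against lactonisation onto the C8 ester.

Step 13
Reactants: 22 but-2-yn-1-ol
Product: 24 (Z)-3-iodobut-2-en-1-ol, via alkenylalanate 23 (not isolated)
Conditions: NaAlH2(OCH2CH2OMe)2, THF, 0 °C → rt; then I2, −78 °C
Reagents that add atoms: iodine (II)
Why: Alkoxide-directed trans-hydroalumination places aluminium on the distal alkyne carbon, and iodinolysis with retention fixes the Z geometry (iodine cis to CH2OH).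

Step 14
Reactants: 21 acetonide; 24 (Z)-3-iodobut-2-en-1-ol
Product: 26 coupled Z-allylic alcohol (C2–C7 chain), via alkylborane 25 (not isolated)
Conditions: 9-BBN (9-borabicyclo[3.3.1]nonane), THF, rt; then 24, PdCl2(dppf) (dppf = 1,1'-bis(diphenylphosphino)ferrocene, 5 mol %), AsPh3, Cs2CO3, DMF/H2O, rt
Reagents that add atoms: none
Why: Anti-Markovnikov hydroboration of the terminal vinyl group and B-alkyl Suzuki–Miyaura coupling form C4–C5 with retention of the vinyl iodide geometry (5Z).

Step 15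
Reactants: 26 coupled Z-allylic alcohol; 27 ethyl propanoate
Product: 29 β-keto ester (C8 ketone, C17 epimers), via lithium enolate 28 (not isolated)
Conditions: LiN(i-Pr)2 (4.5 equiv), 27 (4.5 equiv), THF, −78 °C; add 26, −78 → −20 °C; AcOH
Reagents that add atoms: none
Why: Crossed Claisen condensation of the propanoate enolate with the activated α-silyloxy ester is driven by deprotonation of the product β-keto ester.

Step 16
Reactants: 29 β-keto ester
Product: 30 Z-enal (C7 aldehyde)
Conditions: MnO2, CH2Cl2, rt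
Reagents that add atoms: none
Why: MnO2 oxidises only the primary allylic alcohol and does not isomerise the Z-alkene at room temperature.

Step 17
Reactants: 30 Z-enal β-keto ester
Product: 32 macrocyclic lactone (C8–OH, C9–OSiMe2t-Bu, acetonide), via dihydroxy ester 31 (not isolated)
Conditions: SmI2 (3 equiv), THF/MeOH (10:1), −78 → 0 °C, 2 mM, slow addition; aq. NH4Cl
Reagents that add atoms: none
Why: Proposed new method: the enal ketyl adds to the samarium-chelated β-keto ester ketone (a pinacol-type radical coupling known for β-keto esters in five- and six-membered ring closures) on the Felkin face opposite the C9 silyloxy group and anti to the C17 methyl; the samarium bridge gives the cis-diol (7S,8S) and the C7 alkoxide lactonises onto the ethyl ester, with C17 settling as methyl cis to the C8 hydroxyl.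

Step 18
Reactants: 32 macrocyclic lactone
Product: 33 tetraol lactone (2,8,9,14-tetrahydroxy)
Conditions: HF (48 % aq.), MeCN, 0 °C → rt
Reagents that add atoms: none
Why: Aqueous HF cleaves the silyl ether and the acetonide in one operation under conditions too mild for translactonisation or epimerisation.

Step 19
Reactants: 33 tetraol lactone
Product: 34 target
Conditions: Ac2O (3.5 equiv), pyridine, 4-(dimethylamino)pyridine (cat.), CH2Cl2, 0 °C
Reagents that add atoms: acetic anhydride (CC(=O)OC(C)=O)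
Why: Acyl-transfer-catalysed acetylation esterifies the three secondary hydroxyls (C2, C9, C14) and leaves the hindered tertiary C8 hydroxyl free.

**Compound list**
1 | 2-methylphenol (o-cresol) | Cc1ccccc1O | starting material
2 | 4,4-dimethoxy-2-methylcyclohexa-2,5-dien-1-one | CC1=CC(OC)(OC)C=CC1=O | intermediate
3 | 4,4-dimethoxy-2-methylcyclohex-2-en-1-one | CC1=CC(OC)(OC)CCC1=O | intermediate
4 | (S)-4,4-dimethoxy-2-methylcyclohex-2-en-1-ol | O[C@H]1CCC(OC)(OC)C=C1C | intermediate
5 | (S)-4-hydroxy-3-methylcyclohex-2-en-1-one | O[C@H]1CCC(=O)C=C1C | intermediate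
6 | chloro(dimethyl)vinylsilane | C=C[Si](C)(C)Cl | starting material
7 | chloro(1,2-dibromoethyl)dimethylsilane | BrCC(Br)[Si](C)(C)Cl | intermediate
8 | (1-bromovinyl)chlorodimethylsilane | C=C(Br)[Si](C)(C)Cl | intermediate
9 | (S)-4-{[(1-bromovinyl)dimethylsilyl]oxy}-3-methylcyclohex-2-en-1-one | C=C(Br)[Si](C)(C)O[C@H]1CCC(=O)C=C1C | intermediate
10 | ethyl glyoxylate (ethyl 2-oxoacetate) | CCOC(=O)C=O | starting material
11 | diethylboron enolate (C10=C11–OBEt2) of the cis-fused cyclised siloxane ketone | C=C1[Si](C)(C)O[C@H]2CCC(OB(CC)CC)=C[C@@]12C | intermediate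
12 | ethyl (2R)-2-hydroxy-2-[(3aR,4S,7aS)-2,2,3a-trimethyl-3-methylidene-5-oxooctahydro-1,2-benzoxasilol-4-yl]acetate (cis ring fusion; side chain cis to the angular methyl) | C=C1[Si](C)(C)O[C@H]2CCC(=O)[C@H]([C@@H](O)C(=O)OCC)[C@@]12C | intermediate
13 | tert-butyldimethylsilyl ether of 12 at the side-chain hydroxyl (C9) | C=C1[Si](C)(C)O[C@H]2CCC(=O)[C@H]([C@@H](O[Si](C)(C)C(C)(C)C)C(=O)OCC)[C@@]12C | intermediate
14 | C11=C12 enol triflate of 13 | C=C1[Si](C)(C)O[C@H]2CC=C(OS(=O)(=O)C(F)(F)F)[C@H]([C@@H](O[Si](C)(C)C(C)(C)C)C(=O)OCC)[C@@]12C | intermediate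
15 | C11-methyl C11=C12 cyclohexene siloxane (triflate of 14 replaced by CH3) | C=C1[Si](C)(C)O[C@H]2CC=C(C)[C@H]([C@@H](O[Si](C)(C)C(C)(C)C)C(=O)OCC)[C@@]12C | intermediate
16 | ring A β-hydroxy methyl ketone: ethyl (R)-2-silyloxy-2-(ring A) acetate with C1 bearing CH3 and acetyl, C14–OH cis to acetyl, side chain trans to acetyl | O[C@H]1CC=C(C)[C@H]([C@@H](O[Si](C)(C)C(C)(C)C)C(=O)OCC)[C@@]1(C)C(C)=O | intermediate
17 | Mannich base of 16 (C2 ketone carrying CH2CH2NMe2) | O[C@H]1CC=C(C)[C@H]([C@@H](O[Si](C)(C)C(C)(C)C)C(=O)OCC)[C@@]1(C)C(=O)CCN(C)C | intermediate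
18 | trimethylammonium iodide of 17 | O[C@H]1CC=C(C)[C@H]([C@@H](O[Si](C)(C)C(C)(C)C)C(=O)OCC)[C@@]1(C)C(=O)CC[N+](C)(C)C.[I-] | intermediate
19 | β-hydroxy vinyl ketone (C2 ketone, C3=C4 vinyl; other centres as in 16) | O[C@H]1CC=C(C)[C@H]([C@@H](O[Si](C)(C)C(C)(C)C)C(=O)OCC)[C@@]1(C)C(=O)C=C | intermediate
20 | syn-1,3-diol: (2R)-vinyl carbinol at C2, C14–OH, centres as in 34 | O[C@H]1CC=C(C)[C@H]([C@@H](O[Si](C)(C)C(C)(C)C)C(=O)OCC)[C@@]1(C)[C@H](O)C=C | intermediate
21 | acetonide of 20 (O2 and O14 bridged by CMe2; cis-fused dioxane on ring A) | CC1(C)O[C@H]2CC=C(C)[C@H]([C@@H](O[Si](C)(C)C(C)(C)C)C(=O)OCC)[C@@]2(C)[C@@H](C=C)O1 | intermediate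
22 | but-2-yn-1-ol | CC#CCO | starting material
23 | sodium cyclic alkenylalanate from trans-hydroalumination of 22 | CC1=CCO[Al-]1(OCCOC)OCCOC.[Na+] | intermediate
24 | (Z)-3-iodobut-2-en-1-ol | C/C(I)=C/CO | intermediate
25 | B-alkyl-9-BBN adduct of 21 (boron on C4) | CC1(C)O[C@H]2CC=C(C)[C@H]([C@@H](O[Si](C)(C)C(C)(C)C)C(=O)OCC)[C@@]2(C)[C@@H](CCB3C4CCCC3CCC4)O1 | intermediate
26 | coupled ester alcohol: C2–C3–C4–C5(CH3)=C6–C7H2OH chain with 5Z alkene on acetonide 21 | CC1(C)O[C@H]2CC=C(C)[C@H]([C@@H](O[Si](C)(C)C(C)(C)C)C(=O)OCC)[C@@]2(C)[C@@H](CC/C(C)=C\CO)O1 | intermediate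
27 | ethyl propanoate | CCC(=O)OCC | starting material
28 | lithium enolate of ethyl propanoate | CC=C([O-])OCC.[Li+] | intermediate
29 | β-keto ester: C8 ketone carrying CH(CH3)CO2Et (C17 epimers), C7 allylic alcohol | CC1(C)O[C@H]2CC=C(C)[C@H]([C@@H](O[Si](C)(C)C(C)(C)C)C(=O)C(C)C(=O)OCC)[C@@]2(C)[C@@H](CC/C(C)=C\CO)O1 | intermediate
30 | Z-enal β-keto ester (C7 aldehyde) | CC1(C)O[C@H]2CC=C(C)[C@H]([C@@H](O[Si](C)(C)C(C)(C)C)C(=O)C(C)C(=O)OCC)[C@@]2(C)[C@@H](CC/C(C)=C\C=O)O1 | intermediate
31 | ten-membered cis-7,8-diol ethyl ester (7S,8S,17R; seco-lactone) | CC4(C)O[C@H]1CC=C(C)[C@@H]2[C@@H](O[Si](C)(C)C(C)(C)C)[C@](O)([C@@H](C)C(=O)OCC)[C@@H](O)/C=C(/C)CC[C@@H](O4)[C@@]12C | intermediate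
32 | macrocyclic γ-lactone: 8-hydroxy, 9-O-tert-butyldimethylsilyl, 2,14-O-isopropylidene; all centres as in 34 | CC4(C)O[C@H]1CC=C(C)[C@@H]2[C@@H](O[Si](C)(C)C(C)(C)C)[C@@]3(O)[C@H](/C=C(/C)CC[C@@H](O4)[C@@]12C)OC(=O)[C@@H]3C | intermediate
33 | tetraol lactone (2,8,9,14-tetrahydroxy; triol precursor of 34) | O[C@H]1CC=C(C)[C@@H]2[C@@H](O)[C@@]3(O)[C@H](/C=C(/C)CC[C@@H](O)[C@@]12C)OC(=O)[C@@H]3C | intermediate
34 | target, (1S,2R,5Z,7S,8S,9R,10S,14S,17R) | CC(=O)O[C@H]1CC=C(C)[C@@H]2[C@@H](OC(C)=O)[C@@]3(O)[C@H](/C=C(/C)CC[C@@H](OC(C)=O)[C@@]12C)OC(=O)[C@@H]3C | target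

**Totals**
Total step count: 19. Longest linear sequence: 17 (steps 1–3, 5–12, 14–19).

**Steps most likely to fail**

Step 6 (radical cyclisation/aldol cascade). The vinyl radical may be reduced by tin hydride, or shift a hydrogen, before it cyclises. The fallback sets out from 5 and returns at 19; it uses the slower-reducing α-silylmethyl radical and builds the C2 ketone afterwards. Silylate 5 with (bromomethyl)chlorodimethylsilane to the (bromomethyl)dimethylsilyl ether F1. Bu3SnH/Et3B cyclisation and glyoxylate trapping as in step 6 give the saturated siloxane aldol F2. Protection gives the silyl ether F3, then the enol triflate F4 and the C11-methyl alkene F5 follow as in steps 7 and 8. Tamao oxidation gives the 1,3-diol F6 (C2 as CH2OH). Selective oxidation of the primary alcohol (TEMPO, PhI(OAc)2) gives the aldehyde F7, CH2=CHMgBr at −78 °C gives the allylic alcohol F8 (C2 epimers), and MnO2 oxidises only this allylic alcohol to 19. C2 is then set in step 11.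

Step 15 (crossed Claisen on a hindered α-silyloxy ester). The fallback sets out from 26 and returns at 32; it replaces enolate acylation by aldehyde homologation. Reduce 26 with i-Bu2AlH at −78 °C to the α-silyloxy aldehyde F9. A Roskamp reaction with methyl 2-diazopropanoate and SnCl2 gives the methyl β-keto ester F10. MnO2 gives the enal F11, and the SmI2 closure of step 17 then gives 32 with loss of methanol.

Step 17 (SmI2 macrocyclisation). Reductive loss of the C9 silyloxy group next to the ketone, or simple carbonyl reduction, may outrun the ten-membered ring closure. The fallback sets out from 30 and returns at 33; it removes the ketone and closes the ring by ketyl–olefin addition instead. Convert 30 with t-BuMe2SiCl and imidazole into the silyl enol ether F12 (a β-silyloxy enoate). SmI2 then adds the C7 ketyl to C8 of the enoate with lactonisation, giving the bis-silyl lactone F13. HF as in step 18 gives 33.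

**Further compounds**
F1 | step 6 | (S)-4-{[(bromomethyl)dimethylsilyl]oxy}-3-methylcyclohex-2-en-1-one | C[Si](C)(CBr)O[C@H]1CCC(=O)C=C1C
F2 | step 6 | saturated siloxane aldol (C2 as ring CH2; otherwise as 12) | C1[Si](C)(C)O[C@H]2CCC(=O)[C@H]([C@@H](O)C(=O)OCC)[C@@]12C
F3 | step 6 | tert-butyldimethylsilyl ether of F2 | C1[Si](C)(C)O[C@H]2CCC(=O)[C@H]([C@@H](O[Si](C)(C)C(C)(C)C)C(=O)OCC)[C@@]12C
F4 | step 6 | C11=C12 enol triflate of F3 | C1[Si](C)(C)O[C@H]2CC=C(OS(=O)(=O)C(F)(F)F)[C@H]([C@@H](O[Si](C)(C)C(C)(C)C)C(=O)OCC)[C@@]12C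
F5 | step 6 | C11-methyl alkene from F4 | C1[Si](C)(C)O[C@H]2CC=C(C)[C@H]([C@@H](O[Si](C)(C)C(C)(C)C)C(=O)OCC)[C@@]12C
F6 | step 6 | 1,3-diol (C2 hydroxymethyl, C14–OH) | O[C@H]1CC=C(C)[C@H]([C@@H](O[Si](C)(C)C(C)(C)C)C(=O)OCC)[C@@]1(C)CO
F7 | step 6 | β-hydroxy aldehyde (C2 formyl) | O[C@H]1CC=C(C)[C@H]([C@@H](O[Si](C)(C)C(C)(C)C)C(=O)OCC)[C@@]1(C)C=O
F8 | step 6 | allylic alcohol, C2 epimers | O[C@H]1CC=C(C)[C@H]([C@@H](O[Si](C)(C)C(C)(C)C)C(=O)OCC)[C@@]1(C)C(O)C=C
F9 | step 15 | α-silyloxy aldehyde (C8 formyl) from 26 | CC1(C)O[C@H]2CC=C(C)[C@H]([C@@H](O[Si](C)(C)C(C)(C)C)C=O)[C@@]2(C)[C@@H](CC/C(C)=C\CO)O1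
F10 | step 15 | methyl β-keto ester analogue of 29 | CC1(C)O[C@H]2CC=C(C)[C@H]([C@@H](O[Si](C)(C)C(C)(C)C)C(=O)C(C)C(=O)OC)[C@@]2(C)[C@@H](CC/C(C)=C\CO)O1
F11 | step 15 | methyl ester analogue of enal 30 | CC1(C)O[C@H]2CC=C(C)[C@H]([C@@H](O[Si](C)(C)C(C)(C)C)C(=O)C(C)C(=O)OC)[C@@]2(C)[C@@H](CC/C(C)=C\C=O)O1
F12 | step 17 | tert-butyldimethylsilyl enol ether of 30 (C8–OSi, C8=C17) | CC1(C)O[C@H]2CC=C(C)[C@H]([C@@H](O[Si](C)(C)C(C)(C)C)C(O[Si](C)(C)C(C)(C)C)=C(C)C(=O)OCC)[C@@]2(C)[C@@H](CC/C(C)=C\C=O)O1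
F13 | step 17 | macrocyclic lactone with 8,9-bis(tert-butyldimethylsilyl) ethers and 2,14-acetonide | CC4(C)O[C@H]1CC=C(C)[C@@H]2[C@@H](O[Si](C)(C)C(C)(C)C)[C@@]3(O[Si](C)(C)C(C)(C)C)[C@H](/C=C(/C)CC[C@@H](O4)[C@@]12C)OC(=O)[C@@H]3C
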